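**Retrosynthetic overview**
- The target, methyl 3-tricosyl-1H-pyrrole-2-carboxylate, comes from an N-tosyl-3-hydroxypyrrolidine-2-carboxylate by dehydration and loss of p-toluenesulfinate (aromatisation last).
- The pyrrolidine, the only ring, is closed by a Kenner-type aza-Michael (N1–C5) then aldol (C2–C3) between methyl N-tosylglycinate and hexacos-1-en-3-one.
- The enone is released by E1cB from a γ-keto sulfone. Its C3–C4 bond is the key disconnection: tetracosanal as an acyl anion (Breslow intermediate) adds to phenyl vinyl sulfone (Stetter reaction).
- Tetracosanal comes from commercial tetracosan-1-ol.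

Assumption: the target has no stereocentre, so no stereocontrol is needed; the stereocentres of intermediates form as mixtures and are erased in the last step.

**Step 1**
Reactants: 1 tetracosan-1-ol
Product: 2 tetracosanal
Conditions: PhI(OAc)2 (1.2 equiv), TEMPO (10 mol%), CH2Cl2, 40 °C
Reagents that add atoms: none
Why: The TEMPO/PhI(OAc)2 alcohol oxidation (oxoammonium-mediated) is anhydrous and stops at the aldehyde, and warm CH2Cl2 keeps the C24 chain in solution.

**Step 2**
Reactants: 2 tetracosanal; 3 phenyl vinyl sulfone; 4 methyl N-tosylglycinate
Product: 7 methyl 3-hydroxy-1-tosyl-3-tricosylpyrrolidine-2-carboxylate (racemic diastereomer mixture), via keto sulfone 5 (not isolated), via vinyl ketone 6 (not isolated)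
Conditions: 3-benzyl-5-(2-hydroxyethyl)-4-methylthiazolium chloride (20 mol%), Et3N (0.3 equiv), 3 (1.05 equiv), 1,4-dioxane, 75 °C; then 4 (1.5 equiv), DBU (3 equiv), THF, rt
Reagents that add atoms: none
Why: Proposed new method: this is a one-flask merger, not reported as a single operation, of three known events: (a) a Stetter reaction, in which the thiazol-2-ylidene converts 2 into its Breslow intermediate (an acyl anion equivalent) whose carbon attacks the β-carbon of 3, joining the former carbonyl carbon (ring C3) to C4 and giving 5; (b) DBU-induced E1cB loss of benzenesulfinate, which unmasks 6 only after the aldehyde is consumed so that no second Stetter addition can occur; and (c) a Kenner annulation, in which the sulfonamide anion of 4 adds to 6 (N1–C5) and the glycinate carbanion closes C2–C3 by intramolecular aldol; the closest known reaction types are the thiazolium-catalysed aldehyde/vinyl sulfone Stetter addition with base release of the vinyl ketone and the DBU-mediated N-tosylglycinate/vinyl ketone pyrrolidine synthesis; the two stereocentres (C2, C3) form without control and are both destroyed in step 3.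

**Step 3**
Reactants: 7 methyl 3-hydroxy-1-tosyl-3-tricosylpyrrolidine-2-carboxylate
Product: 9 methyl 3-tricosyl-1H-pyrrole-2-carboxylate, via dihydropyrrole 8 (not isolated)
Conditions: POCl3 (3 equiv), pyridine, 0 °C to rt; concentrate; then DBU (5 equiv), toluene, 100 °C
Reagents that add atoms: none
Why: POCl3/pyridine turns the tertiary alcohol into a dichlorophosphate that undergoes E2 elimination to 8 and its double-bond isomers, after which DBU removes the acidic C2–H (or, vinylogously, C4–H of the conjugated isomer), expels p-toluenesulfinate from nitrogen (E1cB) and the 2H-pyrrole tautomerises to the aromatic 1H-pyrrole, which is the dehydration/sulfinate-elimination endgame of the Kenner pyrrole synthesis and leaves no stereocentre.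

**Compound list**
1 | tetracosan-1-ol | CCCCCCCCCCCCCCCCCCCCCCCCO | starting material
2 | tetracosanal | CCCCCCCCCCCCCCCCCCCCCCCC=O | intermediate
3 | phenyl vinyl sulfone | C=CS(=O)(=O)c1ccccc1 | starting material
4 | methyl N-tosylglycinate | COC(=O)CNS(=O)(=O)c1ccc(C)cc1 | starting material
5 | 1-(phenylsulfonyl)hexacosan-3-one | CCCCCCCCCCCCCCCCCCCCCCCC(=O)CCS(=O)(=O)c1ccccc1 | intermediate (not isolated)
6 | hexacos-1-en-3-one | CCCCCCCCCCCCCCCCCCCCCCCC(=O)C=C | intermediate (not isolated)
7 | methyl 3-hydroxy-1-tosyl-3-tricosylpyrrolidine-2-carboxylate (racemic, mixture of C2/C3 diastereomers) | CCCCCCCCCCCCCCCCCCCCCCCC1(O)CCN(S(=O)(=O)c2ccc(C)cc2)C1C(=O)OC | intermediate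
8 | methyl 1-tosyl-3-tricosyl-2,5-dihydro-1H-pyrrole-2-carboxylate (racemic; accompanied by double-bond isomers) | CCCCCCCCCCCCCCCCCCCCCCCC1=CCN(S(=O)(=O)c2ccc(C)cc2)C1C(=O)OC | intermediate (not isolated)
9 | methyl 3-tricosyl-1H-pyrrole-2-carboxylate (achiral) | CCCCCCCCCCCCCCCCCCCCCCCc1cc[nH]c1C(=O)OC | target

**Step count**
Total steps: 3. Longest linear sequence: 3 (1 → 2 → 7 → 9).

**Steps most likely to fail, with fallbacks**

Step 2 carries the highest risk. The one-flask merger is untested, the C24 aldehyde may divert to acyloin or aldol products instead of the Stetter adduct, and residual carbene could oligomerise 6 once it is released. The fallback sets out from 2: vinylmagnesium bromide in THF at 0 °C gives racemic hexacos-1-en-3-ol F1, and activated MnO2 in CH2Cl2 oxidises it to vinyl ketone 6. The route is rejoined at 6, which is treated with 4 and DBU in THF as in the second stage of step 2 to give 7.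

Step 3 is next. Dehydration of the tertiary alcohol may favour the exocyclic alkene or be undercut by retro-aldol, and the isomer mixture may not all converge on the pyrrole under DBU. The fallback sets out from 2: dimethyl (1-diazo-2-oxopropyl)phosphonate with K2CO3 in MeOH/THF gives pentacos-1-yne F2. This undergoes Ag2CO3-catalysed (10 mol%) formal [3+2] cycloaddition with methyl isocyanoacetate in 1,4-dioxane at 80 °C, placing the alkyl group at C3, and rejoins the route at the target 9 without passing through any hydroxypyrrolidine.

Step 1 carries the least risk: over-oxidation or poor solubility of the waxy alcohol. The fallback sets out from 1: TsCl in pyridine gives tetracosyl 4-methylbenzenesulfonate F3, and Kornblum oxidation (DMSO, NaHCO3, 150 °C) converts it to 2, where the route is rejoined.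

**Further compounds**
F1 | step 2 | hexacos-1-en-3-ol (racemic) | CCCCCCCCCCCCCCCCCCCCCCCC(O)C=C
F2 | step 3 | pentacos-1-yne | CCCCCCCCCCCCCCCCCCCCCCCC#C
F3 | step 1 | tetracosyl 4-methylbenzenesulfonate | CCCCCCCCCCCCCCCCCCCCCCCCOS(=O)(=O)c1ccc(C)cc1
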